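## Structural features

The target is a flavone: a benzo-fused 4-pyranone (rings A and C) joined through the single bond C2–C1' to a 2,6-dioxygenated phenyl ring (ring B). It has no stereocentre, so nothing stereochemical has to be set. Ring A is fully substituted (5-OMe, 6-OH, 7-OMe, 8-OMe, O1), so the task is to tell neighbouring oxygens apart: O6 must end as a free phenol between two methyl ethers, and O5, peri to the C4 carbonyl, must end methylated. Ring B is unsymmetrical (2'-OH, 6'-OMe) and doubly ortho-substituted, which makes the acyl electrophile that delivers it hindered. The fragile points are these: the 5-OMe group is the ether most easily lost to Lewis acids, the 6-hydroxy ring is an oxidisable para-alkoxyphenol, ring C can be opened by hard nucleophiles at C2, and a free 2'-OH could re-close an opened ring C the wrong way round. An acyl group on O6 is a further trap, because once O5 is a free phenol beside it a base-induced 1,2-acyl shift from O6 to O5 would scramble the two oxygens. The key step uses the C5–H bond of ring A, which lies peri to the C4 carbonyl of ring C: carbonyl oxygen, C4, C4a and C5 can close a five-membered metallacycle, and no other C–H bond of the molecule can.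

## Logic of the disconnections

15 to 14: the O6–S and O2'–S bonds are cut. Both phenols that end free carry the same sulfonyl group from the first steps to the last, so one operation unmasks both. The forward step demands that hydroxide ion attack sulfur faster than C2 of ring C.

14 to 13: the O5–CH3 bond is cut. The ether peri to the carbonyl is the most labile, so it is made last, and 13 has only one free OH, so there is no selectivity question. The forward step must alkylate a chelated, flanked phenol under base; a sulfonyl group on O6 cannot shift to O5 under these conditions, which an ester could.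

13 to 11 (through 12): the C5–O bond is cut. C5–H is the one C–H bond that the C4 carbonyl can deliver a metal to, so the fourth oxygen of ring A need not be carried through the synthesis. Ring A simplifies to a pentasubstituted arene derived from a 1,2,3-trioxygenated benzene. The forward step demands metalation at C5 only and an oxidant that leaves both aryl rings alone.

11 to 10: the O1–C2 bond of ring C is cut (cyclodehydration). The gain is an open-chain 1,3-diketone. The demand is that only one phenol can close; O2' is sulfonylated, so the ring B oxygen cannot compete.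

10 to 6 and 9: the bond between the methylene carbon (future C3) and the ring B carbonyl carbon (future C2) is cut. This divides the molecule into two halves of similar size. The forward step is C-acylation of a ketone enolate by a 2,6-disubstituted aroyl chloride.

9 to 8 to 7: the C–Cl bond, then the O–S bond. Ring B comes from a commercial acid with the OH/OMe pattern already in place; only the phenol has to be masked before the carboxyl group is activated.

6 to 4 (through 5): the aryl–acetyl bond (future C4a–C4) is cut and the methyl is restored on the oxygen that becomes O1. The sulfonate on the future O6 deactivates its own ortho position, so the acetyl group is expected at the position ortho and para to methoxy groups. AlCl3 then removes exactly the methyl ortho to the new ketone. The demand is one regiochemical choice and one, not two, demethylations.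

4 to 3 to 1 (through 2): the O–S bond, then the aryl C–O bond back to aryl C–CHO. The formyl carbon of 1 marks the one oxygen that must differ from its neighbours; the forward Dakin oxidation only needs the electron-rich aryl group to migrate.

## Other disconnections considered

Alternative 1: The cut runs through ring A itself. Its six carbons come from dimethyl squarate A1 plus a two-carbon methoxyvinyl unit, and the C4a–C8a bond is formed last. In the forward key step, thermolysis of cyclobutenone A2 would open the four-membered ring to a dienylketene, which would electrocyclise and tautomerise to phenol A3. In its favour, every oxygen of ring A is placed by construction, with O6 as a silyl ether and O1 as a free phenol. No C–H oxidation is needed, and the final unmasking by fluoride would be milder than the sulfonate hydrolysis of step 10. On these points it is the better plan. Against it, A3 still lacks the C4 carbon. An acyl group would have to enter the single free position of a pentasubstituted, acid-sensitive silyloxyarene. The resulting doubly flanked ketone would then have to be joined to the hindered ring B unit. Cryogenic organometallic chemistry and a high-temperature thermolysis are also required. On structure, both plans are regiochemically unambiguous; the alternative differentiates O5 and O6 at the start, the chosen plan at the end. On mechanism, the pericyclic cascade has no site-selectivity question, which is an advantage, but its weak steps lie outside the key step. On step economy the two are about equal: three steps to A3, then acylation, diketone formation, cyclisation, deprotection and the ring B branch.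

Alternative 2: The cut is O1–C8a, so ring C closes by forming the aryl–oxygen bond. In the forward key step, anodic oxidation of phenolic diketone A4 would give a phenoxonium ion. The enol oxygen would add at C8a, para to the phenol, and proton loss would give A5, one hydrogenolysis from the target. In its favour, the 5-OMe group and the free 6-OH exist before the heterocycle does. There is then no peri C–H activation, no protecting group on O6, no methylation beside a protected oxygen and no metal oxidant, and the end game is milder than step 10. On these points it is equal or better. Against it, a dehydrogenative phenol–enol C–O coupling to a chromone has little precedent and would have to be developed. A5 is a more electron-rich para-alkoxyphenol than A4, so over-oxidation to quinoid products or ipso attack at the methoxy-bearing ortho carbons is likely. The enol and the benzyl ether are also oxidisable. The aryl ketone half of A4 poses the same problem of one differentiated oxygen in a tetraoxygenated benzene, with no shortcut. On structure, both plans converge at a 1,3-diketone and are equal in convergence. On mechanism, the chosen step has geometric site control, while the anodic step relies on the para position being the only free one and has no control over the fate of its product. On step economy the alternative could be one or two steps shorter, at clearly higher risk.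

Alternative 3: The cut is C3'–C4' and C5'–C6', so ring B is built on a finished chromone. In the forward key step, diene A6 would add phenyl vinyl sulfoxide A7, and the adduct would aromatise by loss of its sulfur and silicon leaving groups to give A8. In its favour, the unsymmetrical ring B pattern is written into the diene: the silyloxy carbon becomes C2'–OH and the ketene acetal carbon becomes C6'–OMe. Ring B appears with its phenol free, and the hindered aroylation of step 6 is avoided. On these points it is equal or better. Against it, ring B is the easy part of the molecule and is available as 7. A6 requires a chromone that already carries the complete, differentiated ring A and a ketoester side chain at C2. A7 is a sluggish dienophile, and a hindered, moisture-sensitive diene may desilylate or add to C2=C3 of another chromone before it reacts. On structure, the alternative leaves the real difficulty, ring A, untouched, while the chosen plan addresses it directly. On mechanism, cycloaddition followed by elimination is dependable in general and regiochemistry is not an issue with an ethyne equivalent. On step economy it is clearly longer.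

Key step: step 8

Assumption: both phenols that end free are carried as 4-methylbenzenesulfonates (tosylates) and not as carboxylic esters. An ester on O6 would suit the oxidation but could shift to the neighbouring O5 under the basic methylation. A sulfonyl group is not expected to shift, and it also tolerates AlCl3 (no Fries shift), LiN(SiMe3)2 and hot acid, so no exchange of protecting groups is needed.

## Route

Step 1
Reactants: 1 2,3,4-trimethoxybenzaldehyde
Product: 3 2,3,4-trimethoxyphenol, via 2,3,4-trimethoxyphenyl formate 2 (not isolated)
Conditions: 30% aq. H2O2, cat. H2SO4, MeOH, rt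
Reagents that add atoms: hydrogen peroxide, OO
Why: Acid-catalysed Dakin (Baeyer–Villiger type) oxidation, in which the electron-rich aryl group migrates to oxygen and formate 2 is methanolysed in the same flask; the former aldehyde carbon now marks the oxygen that ends as the free 6-OH.

Step 2
Reactants: 3 2,3,4-trimethoxyphenol
Product: 4 2,3,4-trimethoxyphenyl 4-methylbenzenesulfonate
Conditions: TsCl, Et3N, cat. DMAP, CH2Cl2, 0 °C to rt
Reagents that add atoms: 4-methylbenzenesulfonyl chloride, Cc1ccc(S(=O)(=O)Cl)cc1
Why: Routine O-sulfonylation of a phenol; the tosylate withstands every later reagent up to step 10 and lowers the electron density of the ring it sits on.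

Step 3
Reactants: 4 2,3,4-trimethoxyphenyl 4-methylbenzenesulfonate
Product: 6 1-[2-hydroxy-3,4-dimethoxy-5-(tosyloxy)phenyl]ethanone, via 5-acetyl-2,3,4-trimethoxyphenyl tosylate 5 (not isolated)
Conditions: AcCl, AlCl3 (2.5 equiv), CH2Cl2, 0 °C to rt; aq. HCl
Reagents that add atoms: acetyl chloride, CC(=O)Cl
Why: Friedel–Crafts acylation should enter the position ortho to one methoxy group and para to another, since the only other free position is ortho to the deactivating sulfonate and para to the twisted central methoxy group; AlCl3 chelated between the new ketone and its ortho methoxy group then cleaves that one methyl, the classical acylation with ortho-demethylation of 1,2,3-trimethoxyarenes.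

Step 4
Reactants: 7 2-hydroxy-6-methoxybenzoic acid
Product: 8 2-methoxy-6-(tosyloxy)benzoic acid
Conditions: TsCl, aq. NaOH, THF, 0 °C; then aq. HCl
Reagents that add atoms: 4-methylbenzenesulfonyl chloride, Cc1ccc(S(=O)(=O)Cl)cc1
Why: Schotten–Baumann sulfonylation of the phenoxide of the dianion; any mixed carboxylic–sulfonic anhydride is hydrolysed back to the carboxylate in the cold aqueous base, so only the phenol stays sulfonylated.

Step 5
Reactants: 8 2-methoxy-6-(tosyloxy)benzoic acid
Product: 9 2-methoxy-6-(tosyloxy)benzoyl chloride
Conditions: (COCl)2, cat. DMF, CH2Cl2, 0 °C to rt; evaporated and used crude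
Reagents that add atoms: oxalyl chloride, O=C(Cl)C(Cl)=O
Why: Vilsmeier-type conversion of a carboxylic acid to its chloride; with the phenol masked there is no self-condensation and the sulfonate is inert.

Step 6
Reactants: 6 1-[2-hydroxy-3,4-dimethoxy-5-(tosyloxy)phenyl]ethanone; 9 2-methoxy-6-(tosyloxy)benzoyl chloride
Product: 10 1-[2-hydroxy-3,4-dimethoxy-5-(tosyloxy)phenyl]-3-[2-methoxy-6-(tosyloxy)phenyl]propane-1,3-dione
Conditions: LiN(SiMe3)2 (3.1 equiv), THF, −78 °C; then 9, −78 °C to rt; aq. HCl
Reagents that add atoms: none
Why: Crossed Claisen acylation of the phenoxide–enolate dianion of 6, the one-flask form of the Baker–Venkataraman synthesis; the third equivalent of base ionises the more acidic diketone as it forms, any O-aroylated phenoxide rearranges to the same diketone under the excess base, and the tosylates have no acidic hydrogen for LiN(SiMe3)2 to remove.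

Step 7
Reactants: 10 1-[2-hydroxy-3,4-dimethoxy-5-(tosyloxy)phenyl]-3-[2-methoxy-6-(tosyloxy)phenyl]propane-1,3-dione
Product: 11 7,8-dimethoxy-2-[2-methoxy-6-(tosyloxy)phenyl]-4-oxo-4H-chromen-6-yl 4-methylbenzenesulfonate
Conditions: cat. H2SO4, AcOH, 95 °C
Reagents that add atoms: none
Why: Acid-catalysed cyclodehydration of a 2-hydroxyaryl 1,3-diketone to the 4-pyranone; only the ring A phenol is free, so ring C can close in one sense only, and aryl sulfonates are stable to hot protic acid.

Step 8
Reactants: 11 7,8-dimethoxy-2-[2-methoxy-6-(tosyloxy)phenyl]-4-oxo-4H-chromen-6-yl 4-methylbenzenesulfonate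
Product: 13 5-hydroxy-7,8-dimethoxy-2-[2-methoxy-6-(tosyloxy)phenyl]-4-oxo-4H-chromen-6-yl 4-methylbenzenesulfonate, via C5 trifluoroacetate ester 12 (not isolated)
Conditions: [RuCl2(p-cymene)]2 (5 mol %), PhI(OCOCF3)2 (1.5 equiv), CF3CO2H/(CF3CO)2O (4:1), 80 °C; Me2S; then aq. NaHCO3, MeOH, rt
Reagents that add atoms: [bis(trifluoroacetoxy)iodo]benzene, O=C(OI(OC(=O)C(F)(F)F)c1ccccc1)C(F)(F)F (its trifluoroacetate, exchanging with solvent trifluoroacetic acid, OC(=O)C(F)(F)F, supplies the C5 oxygen)
Why: In CF3CO2H, [RuCl2(p-cymene)]2 is opened to a cationic (p-cymene) trifluoroacetate complex of divalent ruthenium, which binds the C4 carbonyl oxygen, the most basic site of 11. Carboxylate-assisted concerted metalation–deprotonation of the peri C5–H bond gives a five-membered ruthenacycle (Ru, O, C4, C4a, C5). PhI(OCOCF3)2 oxidises this to tetravalent ruthenium, and C–O reductive elimination places trifluoroacetate on C5 and returns divalent ruthenium; this is the known ketone-directed ortho C–H oxygenation of aryl ketones, precedented at C5 of chromones and flavones. No ring is closed and no stereocentre is formed; the only new bond is C5–O. The selectivity needed is site selectivity, and it rests on geometry: C3–H would require a four-membered chelate, no ring B C–H can reach the carbonyl-bound metal, and sulfonyl oxygens are too weakly basic to act as competing directing groups. Chemoselectivity against direct oxidation by the trivalent-iodine reagent comes from the two sulfonates, which lower the electron density of rings A and B and are inert to hot acid, and from (CF3CO)2O, which holds the product as ester 12 and not as a free para-methoxyphenol. Excess oxidant is reduced with Me2S before mild hydrolysis releases the hydrogen-bonded 5-phenol 13.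

Step 9
Reactants: 13 5-hydroxy-7,8-dimethoxy-2-[2-methoxy-6-(tosyloxy)phenyl]-4-oxo-4H-chromen-6-yl 4-methylbenzenesulfonate
Product: 14 5,7,8-trimethoxy-2-[2-methoxy-6-(tosyloxy)phenyl]-4-oxo-4H-chromen-6-yl 4-methylbenzenesulfonate
Conditions: Me2SO4, K2CO3, acetone, reflux
Reagents that add atoms: dimethyl sulfate, COS(=O)(=O)OC
Why: Williamson methylation of the only free OH; the chelated phenol needs heat, which is tolerable because a sulfonyl group is geometrically disfavoured from shifting between neighbouring oxygens through a five-membered transition state, and aryl tosylates are inert to K2CO3 in acetone.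

Step 10
Reactants: 14 5,7,8-trimethoxy-2-[2-methoxy-6-(tosyloxy)phenyl]-4-oxo-4H-chromen-6-yl 4-methylbenzenesulfonate
Product: 15 6-hydroxy-2-(2-hydroxy-6-methoxyphenyl)-5,7,8-trimethoxy-4H-chromen-4-one (6,2'-dihydroxy-5,7,8,6'-tetramethoxyflavone)
Conditions: 2 M aq. NaOH, 1,4-dioxane, 60 °C, Ar; then aq. HCl to pH 4
Reagents that add atoms: none
Why: Alkaline hydrolysis of aryl sulfonates by attack of hydroxide ion at sulfur, which keeps both aryl oxygens; no Lewis acid touches the 5-OMe group, the alcohol-free medium forms no alkyl tosylate that could re-alkylate the phenoxides, and C2 is shielded by the doubly ortho-substituted ring B.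

## Compound list

1 | 2,3,4-trimethoxybenzaldehyde | COc1ccc(C=O)c(OC)c1OC | starting material
2 | 2,3,4-trimethoxyphenyl formate | COc1ccc(OC=O)c(OC)c1OC | intermediate (not isolated)
3 | 2,3,4-trimethoxyphenol | COc1ccc(O)c(OC)c1OC | intermediate
4 | 2,3,4-trimethoxyphenyl 4-methylbenzenesulfonate | COc1ccc(OS(=O)(=O)c2ccc(C)cc2)c(OC)c1OC | intermediate
5 | 5-acetyl-2,3,4-trimethoxyphenyl 4-methylbenzenesulfonate | CC(=O)c1cc(OS(=O)(=O)c2ccc(C)cc2)c(OC)c(OC)c1OC | intermediate (not isolated)
6 | 1-[2-hydroxy-3,4-dimethoxy-5-(tosyloxy)phenyl]ethanone | CC(=O)c1cc(OS(=O)(=O)c2ccc(C)cc2)c(OC)c(OC)c1O | intermediate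
7 | 2-hydroxy-6-methoxybenzoic acid | COc1cccc(O)c1C(=O)O | starting material
8 | 2-methoxy-6-(tosyloxy)benzoic acid | COc1cccc(OS(=O)(=O)c2ccc(C)cc2)c1C(=O)O | intermediate
9 | 2-methoxy-6-(tosyloxy)benzoyl chloride | COc1cccc(OS(=O)(=O)c2ccc(C)cc2)c1C(Cl)=O | intermediate
10 | 1-[2-hydroxy-3,4-dimethoxy-5-(tosyloxy)phenyl]-3-[2-methoxy-6-(tosyloxy)phenyl]propane-1,3-dione | COc1cccc(OS(=O)(=O)c2ccc(C)cc2)c1C(=O)CC(=O)c1cc(OS(=O)(=O)c2ccc(C)cc2)c(OC)c(OC)c1O | intermediate
11 | 7,8-dimethoxy-2-[2-methoxy-6-(tosyloxy)phenyl]-4-oxo-4H-chromen-6-yl 4-methylbenzenesulfonate | COc1cccc(OS(=O)(=O)c2ccc(C)cc2)c1-c1cc(=O)c2cc(OS(=O)(=O)c3ccc(C)cc3)c(OC)c(OC)c2o1 | intermediate (key-step precursor)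
12 | 7,8-dimethoxy-2-[2-methoxy-6-(tosyloxy)phenyl]-4-oxo-6-(tosyloxy)-4H-chromen-5-yl trifluoroacetate | COc1cccc(OS(=O)(=O)c2ccc(C)cc2)c1-c1cc(=O)c2c(OC(=O)C(F)(F)F)c(OS(=O)(=O)c3ccc(C)cc3)c(OC)c(OC)c2o1 | intermediate (not isolated)
13 | 5-hydroxy-7,8-dimethoxy-2-[2-methoxy-6-(tosyloxy)phenyl]-4-oxo-4H-chromen-6-yl 4-methylbenzenesulfonate | COc1cccc(OS(=O)(=O)c2ccc(C)cc2)c1-c1cc(=O)c2c(O)c(OS(=O)(=O)c3ccc(C)cc3)c(OC)c(OC)c2o1 | intermediate (key-step product)
14 | 5,7,8-trimethoxy-2-[2-methoxy-6-(tosyloxy)phenyl]-4-oxo-4H-chromen-6-yl 4-methylbenzenesulfonate | COc1cccc(OS(=O)(=O)c2ccc(C)cc2)c1-c1cc(=O)c2c(OC)c(OS(=O)(=O)c3ccc(C)cc3)c(OC)c(OC)c2o1 | intermediate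
15 | 6-hydroxy-2-(2-hydroxy-6-methoxyphenyl)-5,7,8-trimethoxy-4H-chromen-4-one | COc1cccc(O)c1-c1cc(=O)c2c(OC)c(O)c(OC)c(OC)c2o1 | target

## Step count and least certain steps

Total step count: 10. Longest linear sequence: 8 steps (1, 2, 3, 6, 7, 8, 9, 10); the ring B branch (steps 4 and 5) joins at step 6.

Step 8 (key step). The most likely failure is slow cyclometalation at C5–H, which is flanked by the sulfonate on C6 and sits on a ring made electron-poor. The oxidant would then be consumed unproductively or attack ring B. A second failure is oxidative demethylation at the para 8-OMe group if ester 12 is hydrolysed before the oxidant is destroyed. The fallback brings O5 in with the ring A building block by classical chemistry. It sets out from 9 and re-enters at 14. Purchased 1-(2-hydroxy-3,4,6-trimethoxyphenyl)ethanone F1 would undergo Elbs oxidation (K2S2O8, aq. NaOH) to potassium 3-acetyl-4-hydroxy-2,5,6-trimethoxyphenyl sulfate F2. Warm dilute HCl would hydrolyse this to 1-(2,5-dihydroxy-3,4,6-trimethoxyphenyl)ethanone F3. TsCl with K2CO3 in acetone would sulfonylate the non-chelated OH to give 1-[2-hydroxy-3,4,6-trimethoxy-5-(tosyloxy)phenyl]ethanone F4. Acylation of its dianion (LiN(SiMe3)2, THF) with 9 would give 1-[2-hydroxy-3,4,6-trimethoxy-5-(tosyloxy)phenyl]-3-[2-methoxy-6-(tosyloxy)phenyl]propane-1,3-dione F5. Cyclodehydration (cat. H2SO4, AcOH) would give 14.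

Step 3. Two things may go wrong: acylation at the position next to the sulfonate, or loss of a second methyl group (the one beside the new phenol) on prolonged contact with AlCl3. The fallback builds the same ketone from a symmetrical hydroquinone, where acylation has no regiochemical choice. It sets out from 3 and returns at 6. Oxidative demethylation of 3 with (NH4)2Ce(NO3)6 in MeCN/H2O would give 2,3-dimethoxy-1,4-benzoquinone F6. Na2S2O4 would reduce this to 2,3-dimethoxybenzene-1,4-diol F7. BF3·OEt2 in AcOH at 90 °C would C-acetylate it to 1-(2,5-dihydroxy-3,4-dimethoxyphenyl)ethanone F8. TsCl with K2CO3 in acetone would then sulfonylate the non-chelated OH selectively to give 6.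

Step 6. The intermolecular C-acylation may be too slow with an aroyl chloride flanked by two ortho substituents, so the enolate would be lost to proton exchange and self-condensation. The fallback replaces the acyl electrophile by the less hindered aldehyde and closes ring C oxidatively. It sets out from 6 and returns at 11. Purchased 2-hydroxy-6-methoxybenzaldehyde F9 would be tosylated (TsCl, Et3N) to 2-formyl-3-methoxyphenyl 4-methylbenzenesulfonate F10. Acid-catalysed Claisen–Schmidt condensation with 6 (HCl generated from SOCl2 in EtOH, rt) would give (E)-1-[2-hydroxy-3,4-dimethoxy-5-(tosyloxy)phenyl]-3-[2-methoxy-6-(tosyloxy)phenyl]prop-2-en-1-one F11. Catalytic I2 in DMSO at 130 °C would cyclise and dehydrogenate it to 11.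

Step 10. Hydroxide ion may add at C2 and open ring C in competition with S–O cleavage, after which re-closure through the ring B phenol becomes possible. The fallback moves the alkaline cleavage to 13, where the ionised, chelated 5-phenoxide should make the pyranone much less electrophilic, and ends with a neutral hydrogenolysis. It sets out from 13, also replaces step 9, and returns at 15. NaOH in aqueous dioxane under Ar would convert 13 into 5,6-dihydroxy-2-(2-hydroxy-6-methoxyphenyl)-7,8-dimethoxy-4H-chromen-4-one F12. BnBr (2 equiv) with K2CO3 in acetone would benzylate the 6- and 2'-phenols and spare the chelated 5-OH, giving 6-(benzyloxy)-2-[2-(benzyloxy)-6-methoxyphenyl]-5-hydroxy-7,8-dimethoxy-4H-chromen-4-one F13. Me2SO4 with K2CO3 would give 6-(benzyloxy)-2-[2-(benzyloxy)-6-methoxyphenyl]-5,7,8-trimethoxy-4H-chromen-4-one F14. H2 over Pd/C in EtOAc would give 15. Benzyl ethers cannot shift between oxygens, so the methylation stays unambiguous.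

## Further compounds

F1 | step 8 | 1-(2-hydroxy-3,4,6-trimethoxyphenyl)ethanone (purchased) | CC(=O)c1c(O)c(OC)c(OC)cc1OC
F2 | step 8 | potassium 3-acetyl-4-hydroxy-2,5,6-trimethoxyphenyl sulfate | CC(=O)c1c(O)c(OC)c(OC)c(OS(=O)(=O)[O-])c1OC.[K+]
F3 | step 8 | 1-(2,5-dihydroxy-3,4,6-trimethoxyphenyl)ethanone | CC(=O)c1c(O)c(OC)c(OC)c(O)c1OC
F4 | step 8 | 1-[2-hydroxy-3,4,6-trimethoxy-5-(tosyloxy)phenyl]ethanone | CC(=O)c1c(O)c(OC)c(OC)c(OS(=O)(=O)c2ccc(C)cc2)c1OC
F5 | step 8 | 1-[2-hydroxy-3,4,6-trimethoxy-5-(tosyloxy)phenyl]-3-[2-methoxy-6-(tosyloxy)phenyl]propane-1,3-dione | COc1cccc(OS(=O)(=O)c2ccc(C)cc2)c1C(=O)CC(=O)c1c(O)c(OC)c(OC)c(OS(=O)(=O)c2ccc(C)cc2)c1OC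
F6 | step 3 | 2,3-dimethoxy-1,4-benzoquinone | COC1=C(OC)C(=O)C=CC1=O
F7 | step 3 | 2,3-dimethoxybenzene-1,4-diol | COc1c(O)ccc(O)c1OC
F8 | step 3 | 1-(2,5-dihydroxy-3,4-dimethoxyphenyl)ethanone | CC(=O)c1cc(O)c(OC)c(OC)c1O
F9 | step 6 | 2-hydroxy-6-methoxybenzaldehyde (purchased) | COc1cccc(O)c1C=O
F10 | step 6 | 2-formyl-3-methoxyphenyl 4-methylbenzenesulfonate | COc1cccc(OS(=O)(=O)c2ccc(C)cc2)c1C=O
F11 | step 6 | (E)-1-[2-hydroxy-3,4-dimethoxy-5-(tosyloxy)phenyl]-3-[2-methoxy-6-(tosyloxy)phenyl]prop-2-en-1-one | COc1cccc(OS(=O)(=O)c2ccc(C)cc2)c1/C=C/C(=O)c1cc(OS(=O)(=O)c2ccc(C)cc2)c(OC)c(OC)c1O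
F12 | step 10 | 5,6-dihydroxy-2-(2-hydroxy-6-methoxyphenyl)-7,8-dimethoxy-4H-chromen-4-one | COc1cccc(O)c1-c1cc(=O)c2c(O)c(O)c(OC)c(OC)c2o1
F13 | step 10 | 6-(benzyloxy)-2-[2-(benzyloxy)-6-methoxyphenyl]-5-hydroxy-7,8-dimethoxy-4H-chromen-4-one | COc1cccc(OCc2ccccc2)c1-c1cc(=O)c2c(O)c(OCc3ccccc3)c(OC)c(OC)c2o1
F14 | step 10 | 6-(benzyloxy)-2-[2-(benzyloxy)-6-methoxyphenyl]-5,7,8-trimethoxy-4H-chromen-4-one | COc1cccc(OCc2ccccc2)c1-c1cc(=O)c2c(OC)c(OCc3ccccc3)c(OC)c(OC)c2o1
A1 | alternative 1 | dimethyl squarate (3,4-dimethoxycyclobut-3-ene-1,2-dione) | COC1=C(OC)C(=O)C1=O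
A2 | alternative 1 | 4-(tert-butyldimethylsilyloxy)-2,3-dimethoxy-4-(1-methoxyethenyl)cyclobut-2-en-1-one (racemic) | C=C(OC)C1(O[Si](C)(C)C(C)(C)C)C(OC)=C(OC)C1=O
A3 | alternative 1 | 4-(tert-butyldimethylsilyloxy)-2,3,5-trimethoxyphenol | COc1cc(O)c(OC)c(OC)c1O[Si](C)(C)C(C)(C)C
A4 | alternative 2 | 1-[2-(benzyloxy)-6-methoxyphenyl]-3-(3-hydroxy-2,4,5-trimethoxyphenyl)propane-1,3-dione | COc1cccc(OCc2ccccc2)c1C(=O)CC(=O)c1cc(OC)c(OC)c(O)c1OC
A5 | alternative 2 | 2-[2-(benzyloxy)-6-methoxyphenyl]-6-hydroxy-5,7,8-trimethoxy-4H-chromen-4-one | COc1cccc(OCc2ccccc2)c1-c1cc(=O)c2c(OC)c(O)c(OC)c(OC)c2o1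
A6 | alternative 3 | 6-(benzyloxy)-5,7,8-trimethoxy-2-[1-methoxy-1,3-bis(trimethylsilyloxy)buta-1,3-dien-2-yl]-4H-chromen-4-one | C=C(O[Si](C)(C)C)C(=C(OC)O[Si](C)(C)C)c1cc(=O)c2c(OC)c(OCc3ccccc3)c(OC)c(OC)c2o1
A7 | alternative 3 | phenyl vinyl sulfoxide (racemic) | C=CS(=O)c1ccccc1
A8 | alternative 3 | 6-(benzyloxy)-2-(2-hydroxy-6-methoxyphenyl)-5,7,8-trimethoxy-4H-chromen-4-one | COc1cccc(O)c1-c1cc(=O)c2c(OC)c(OCc3ccccc3)c(OC)c(OC)c2o1
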